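Everything rests on cutting the strained trans-fused gem-dimethylcyclobutane (C1, C9, C10, C11) back to a strain-free pyrrolidine that holds one nitrogen atom between C10 and C11. N-Amination of this amine and loss of N2 join C10 to C11 in a single operation and shrink the five-membered ring to the four-membered one. C1 and C9, being β to nitrogen, keep the trans relation set earlier. The precursor is the complete chroman-fused cyclononane carrying the trans-fused 2,2-dimethylpyrrolidine, a C8 dioxolane and an oxidant-proof dibromodimethoxy arene. It is reached by asymmetric coumarin arylation, radical quaternisation of C4, ring-closing metathesis and a regiospecific silyl nitronate Michael/hydroxymethylation sequence.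

Key step: step 20

Atom labels used for all intermediates:
- C1–C9 form the nine-membered ring.
- C4 is the O-bearing quaternary carbon, C5 its CH neighbour, and C8 the carbonyl/methylene carbon.
- C1 (bonded to CMe2 = C11) and C9 (bonded to CH2 = C10) are the small-ring fusion carbons.
- C1' is the benzylic CH.
- a1–a6 are the arene carbons, counted from a1 (on C1') to a6 (on O).

Remark on stereochemistry: in the target the C4 methyl, the C5 side chain (C6) and the C1' phenyl lie on one face of the pyran ring. C5 must therefore be set against the thermodynamic trans preference (step 3).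

Remark on regiochemistry: after conjugate addition C8 is flanked by two CH2 groups. C10 is therefore introduced through a regiodefined silyl enol ether (steps 14 and 15), not by enolisation of the ketone.

Assumption: the antipodes of SEGPHOS (step 1) and of the ammonium bifluoride (step 14) are assigned by analogy with simpler coumarins and cycloalkenones. The mirror-image catalyst would be used should the sense prove opposite.

Step 1
Reactants: 1 5,7-dimethoxycoumarin; 2 phenylboronic acid
Product: 3 (4S)-5,7-dimethoxy-4-phenylchroman-2-one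
Conditions: Rh(acac)(C2H4)2 (3 mol %), (S)-SEGPHOS, excess 2, dioxane/H2O 10:1, 60 °C
Reagents that add atoms: phenylboronic acid (2), OB(O)c1ccccc1
Why: Hayashi–Miyaura asymmetric 1,4-addition of an arylrhodium species to the coumarin C3=C4 bond, a reaction established for coumarins, in which the (S)-bisphosphine selects the alkene face and so sets C1' as S.

Step 2
Reactants: 3 (4S)-5,7-dimethoxy-4-phenylchroman-2-one; 4 tert-butyl(3-iodopropoxy)dimethylsilane
Product: 6 (3R,4S)-3-[3-(tert-butyldimethylsilyloxy)propyl]-5,7-dimethoxy-4-phenylchroman-2-one (3,4-trans), via lithium enolate 5 (not isolated)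
Conditions: LiN(i-Pr)2, THF, −78 °C; 4, DMPU, −78 → −30 °C
Reagents that add atoms: tert-butyl(3-iodopropoxy)dimethylsilane (4), CC(C)(C)[Si](C)(C)OCCCI
Why: Lactone enolate alkylation brings in C6–C8 at C5; the iodide enters opposite the pseudoaxial C1' phenyl, so the trans isomer should form, and its C5 configuration is inverted in step 3.

Step 3
Reactants: 6 trans-lactone
Product: 8 (3S,4S)-3-[3-(tert-butyldimethylsilyloxy)propyl]-5,7-dimethoxy-4-phenylchroman-2-one (3,4-cis), via lithium enolate 7 (not isolated)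
Conditions: LiN(i-Pr)2, THF, −78 °C; 2,6-di-tert-butyl-4-methylphenol, THF, −78 °C; cold pH 7 buffer
Reagents that add atoms: none
Why: Kinetic protonation of a planar lactone enolate: the bulky phenol delivers the proton to the face away from the phenyl group (held pseudoaxial by the peri a2 methoxy group), which pushes the side chain onto the phenyl face and gives the contra-thermodynamic C5 (S), cis to C1'.

Step 4
Reactants: 8 cis-lactone
Product: 9 (3S,4S)-3-[3-(tert-butyldimethylsilyloxy)propyl]-5,7-dimethoxy-2-methylidene-4-phenylchroman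
Conditions: Cp2TiMe2 (2.5 equiv), toluene, 70 °C, dark; basic alumina
Reagents that add atoms: dimethyltitanocene, [CH3-].[CH3-].[Ti+4].c1cc[cH-]c1.c1cc[cH-]c1
Why: Petasis methylenation of the lactone carbonyl proceeds through Cp2Ti=CH2 under neutral conditions, so the labile cis C5 centre next to the carbonyl is not epimerised and the future C4 methyl carbon is installed.

Step 5
Reactants: 9 exocyclic enol ether; 10 methyl acrylate
Product: 11 methyl 3-{(2R,3S,4S)-3-[3-(tert-butyldimethylsilyloxy)propyl]-5,7-dimethoxy-2-methyl-4-phenylchroman-2-yl}propanoate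
Conditions: Fe(acac)3 (20 mol %), PhSiH3 (2.5 equiv), 10 (3 equiv), Na2HPO4, EtOH, 60 °C
Reagents that add atoms: methyl acrylate (10), C=CC(=O)OC
Why: Iron-hydride hydrogen-atom transfer to the terminal CH2 of the enol ether gives the tertiary α-aryloxy C4 radical, which adds to the acrylate (Giese-type reductive olefin cross-coupling) on the face opposite the C5 side chain and the C1' phenyl, fixing C4 as R without any cationic or basic intermediate that could epimerise C5.

Step 6
Reactants: 11 methyl ester
Product: 12 3-{(2R,3S,4S)-3-[3-(tert-butyldimethylsilyloxy)propyl]-5,7-dimethoxy-2-methyl-4-phenylchroman-2-yl}propanal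
Conditions: i-Bu2AlH (1.1 equiv), CH2Cl2, −78 °C; Rochelle salt
Reagents that add atoms: none
Why: Partial ester reduction stops at the aldehyde (C1) because the tetrahedral aluminium hemiacetal persists at −78 °C, and silyl ether, aryl ethers and chroman are inert.

Step 7
Reactants: 12 aldehyde
Product: 13 (2R,3S,4S)-2-(but-3-en-1-yl)-3-[3-(tert-butyldimethylsilyloxy)propyl]-5,7-dimethoxy-2-methyl-4-phenylchroman
Conditions: Ph3PCH3Br, KOt-Bu, THF, 0 °C
Reagents that add atoms: methyltriphenylphosphonium bromide, C[P+](c1ccccc1)(c1ccccc1)c1ccccc1.[Br-]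
Why: Wittig methylenation of an unhindered aldehyde without an α-stereocentre gives the C3–C2–C1=CH2 arm for metathesis.

Step 8
Reactants: 13 silyl ether
Product: 14 3-[(2R,3S,4S)-2-(but-3-en-1-yl)-5,7-dimethoxy-2-methyl-4-phenylchroman-3-yl]propan-1-ol
Conditions: Bu4NF, THF, rt
Reagents that add atoms: none
Why: Fluoride-induced cleavage of the primary silyl ether frees C8–OH and touches nothing else.

Step 9
Reactants: 14 primary alcohol
Product: 15 3-[(2R,3S,4S)-2-(but-3-en-1-yl)-5,7-dimethoxy-2-methyl-4-phenylchroman-3-yl]propanal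
Conditions: Dess–Martin periodinane, CH2Cl2, 0 °C → rt
Reagents that add atoms: none
Why: Dess–Martin oxidation gives the C8 aldehyde under near-neutral conditions; C5 is γ to the carbonyl and cannot epimerise.

Step 10
Reactants: 15 aldehyde
Product: 16 5-[(2R,3S,4S)-2-(but-3-en-1-yl)-5,7-dimethoxy-2-methyl-4-phenylchroman-3-yl]pent-1-en-3-ol (both C8 epimers)
Conditions: CH2=CHMgBr, THF, −78 °C; aq. NH4Cl
Reagents that add atoms: vinylmagnesium bromide, C=C[Mg]Br
Why: Grignard 1,2-addition attaches C9; the uncontrolled C8 carbinol centre is erased in step 11.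

Step 11
Reactants: 16 allylic alcohol
Product: 17 5-[(2R,3S,4S)-2-(but-3-en-1-yl)-5,7-dimethoxy-2-methyl-4-phenylchroman-3-yl]pent-1-en-3-one
Conditions: Dess–Martin periodinane, CH2Cl2, 0 °C
Reagents that add atoms: none
Why: Dess–Martin oxidation of the allylic alcohol gives a single vinyl ketone, used promptly to avoid polymerisation.

Step 12
Reactants: 17 vinyl ketone diene
Product: 18 (4R,5S,1'S)-chroman-fused (Z)-cyclononenone (C8 ketone, Z C1=C9 alkene, C4 methyl, C1' phenyl, a2/a4 methoxy)
Conditions: second-generation Hoveyda–Grubbs catalyst (10 mol %, in portions), 1,4-benzoquinone (20 mol %), toluene (1 mM), 80 °C, argon sparge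
Reagents that add atoms: none
Why: Ring-closing metathesis of a terminal alkene with a vinyl ketone; the two arms sit trans on adjacent chroman carbons, one of them quaternary (gem-disubstituent effect), which favours closure, and the ring size should impose the Z alkene.

Step 13
Reactants: 19 2-nitropropane
Product: 20 trimethylsilyl propan-2-ylideneazinate (silyl nitronate of 19)
Conditions: Me3SiCl, Et3N, MeCN, 0 °C → rt; distillation
Reagents that add atoms: chlorotrimethylsilane, C[Si](C)(C)Cl
Why: O-Silylation of the nitronate of a secondary nitroalkane is a standard preparation of a distillable silyl nitronate.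

Step 14
Reactants: 18 cyclononenone; 20 silyl nitronate
Product: 21 (1R,4R,5S,1'S)-C8 trimethylsilyl enol ether (ring-cis C8=C9) bearing the 2-nitropropan-2-yl group (C11) at C1
Conditions: 20 (1.5 equiv), (R,R)-N-spiro bis(3,3'-diaryl-1,1'-binaphthyl-2,2'-dimethylene)ammonium hydrogen difluoride, aryl = 3,5-(CF3)2C6H3 (5 mol %), THF, −78 → −40 °C
Reagents that add atoms: silyl nitronate (20), CC(C)=[N+]([O-])O[Si](C)(C)C
Why: Bifluoride-triggered Mukaiyama-type Michael addition of a silyl nitronate to a cyclic enone: the free nitronate forms the congested C1–C11 bond and the silyl group passes to the enolate oxygen, storing the C8=C9 regiochemistry, while attack on the exposed Re face of C1 (the ring should fold with C5–H, not the C4 methyl, pointing inwards) is reinforced by the chiral cation and gives C1 as R.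

Step 15
Reactants: 21 silyl enol ether; 22 formaldehyde
Product: 23 (1R,4R,5S,9R,1'S)-C8 ketone with C9–CH2OH (C10) trans to the C1 2-nitropropan-2-yl group
Conditions: aq. HCHO (37 %), Sc(OTf)3 (10 mol %), THF, 0 °C → rt
Reagents that add atoms: formaldehyde (22), C=O
Why: Aqueous Lewis-acid-catalysed Mukaiyama aldol reaction occurs only at C9 of the preformed enol ether (never at C7) and anti to the bulky C1 substituent, giving the C1/C9 trans arrangement, which is also the one favoured should C9 equilibrate.

Step 16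
Reactants: 23 β-hydroxy ketone
Product: 25 (1R,4R,5S,9R,1'S)-C8 ethylene ketal with free C10–OH, via O-trimethylsilyl ether 24 (not isolated)
Conditions: (Me3SiOCH2)2 (3 equiv), Me3SiOTf (10 mol %), CH2Cl2, −78 → −20 °C; pyridine; K2CO3 (cat.), MeOH
Reagents that add atoms: 1,2-bis(trimethylsilyloxy)ethane, C[Si](C)(C)OCCO[Si](C)(C)C
Why: Noyori-type aprotic ketalisation works at low temperature without water or Brønsted acid, so the β-hydroxy ketone should neither dehydrate nor undergo retro-aldol cleavage, and the transient silyl ether falls off in methanol.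

Step 17
Reactants: 25 hydroxy ketal
Product: 26 C10 methanesulfonate of 25
Conditions: MsCl, Et3N, CH2Cl2, 0 °C
Reagents that add atoms: methanesulfonyl chloride, CS(=O)(=O)Cl
Why: Sulfonylation of the only hydroxyl group; with C8 masked there is no acidic C9–H to trigger β-elimination.

Step 18
Reactants: 26 nitro mesylate
Product: 28 (1R,4R,5S,9R,1'S)-trans-fused 2,2-dimethylpyrrolidine with C8 ketal and a2/a4-dimethoxy arene, via amino mesylate 27 (not isolated)
Conditions: H2 (4 bar), Raney Ni, EtOH, rt; filter; K2CO3, MeCN, 60 °C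
Reagents that add atoms: none
Why: Hydrogenation of the tertiary nitro group gives hindered primary amine 27, which cannot condense with the masked C8 carbonyl and closes the pyrrolidine by 5-exo-tet displacement of the primary C10 mesylate without touching C1 or C9.

Step 19
Reactants: 28 pyrrolidine
Product: 30 (1R,4R,5S,9R,1'S)-trans-fused 2,2-dimethylpyrrolidine with C8 ketal and a3,a5-dibromo-a2,a4-dimethoxy arene, via pyrrolidinium trifluoroacetate 29 (not isolated)
Conditions: CF3CO2H (1.1 equiv), CH2Cl2, 0 °C; NBS (2.05 equiv), −20 → 0 °C, dark; aq. Na2S2O3/NaHCO3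
Reagents that add atoms: N-bromosuccinimide, O=C1CCC(=O)N1Br
Why: Electrophilic aromatic bromination takes the only two free, strongly activated positions a3 and a5 while protonation shields nitrogen from N-bromination; the bromines block and deactivate the arene for step 20 and serve as formyl handles in step 23.

Step 20
Reactants: 30 dibromo pyrrolidine
Product: 33 (1R,4R,5S,9S,1'S)-trans-fused gem-dimethylcyclobutane with C8 ketal and a3,a5-dibromo-a2,a4-dimethoxy arene, via 1,1-diazene 31 (not isolated), via 1,4-biradical 32 (not isolated)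
Conditions: PhI(OH)OTs (2.5 equiv), NH2CO2NH4 (8 equiv), CF3CH2OH, 80 °C, sealed tube
Reagents that add atoms: none
Why: PhI(OH)OTs and ammonia released from the carbamate form an electrophilic iodonitrene that aminates the secondary amine, a second equivalent of the trivalent iodine reagent oxidises the adduct to 1,1-diazene 31, this expels N2 (C11–N breaking first because it frees a tertiary radical) to give singlet 1,4-biradical 32, and coupling of its two termini makes C10–C11. The closest known reaction type is the iodonitrene-mediated contraction of pyrrolidines to cyclobutanes, a one-pot version of the classical oxidation of N-aminopyrrolidines, and a purely dialkyl (α-tertiary/α-primary) substitution pattern lies at the edge of its scope. The four-membered ring closes by intramolecular recombination of the termini of a 1,4-biradical, not by a polar exo or endo cyclisation. No stereocentre is created: C1 and C9 are β to nitrogen, never become radical centres and carry their trans relation from the five- into the four-membered ring. The step needs recombination to outrun C1–C9 β-scission and hydrogen transfer from a C11 methyl group, and the singlet state, the gem-dimethyl compression at C11, the short C10···C11 distance held by the trans fusion and the sp3 ketal at C8 (which denies the scission product an enone) all favour closure. Chemoselectivity rests on the fully substituted, bromine-deactivated arene, which offers no position for aryliodonium formation or arene oxidation in CF3CH2OH, and on the excess carbamate, which buffers the TsOH and spares the dioxolane.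

Step 21
Reactants: 33 cyclobutane ketal
Product: 34 (1R,4R,5S,9S,1'S)-C8 ketone with trans-fused cyclobutane and dibromodimethoxy arene
Conditions: 1 M HCl, THF, rt
Reagents that add atoms: water, O
Why: Acid hydrolysis of the dioxolane is helped by relief of strain at the crowded sp3 C8 of the medium ring, and the deactivated aryl tert-alkyl ether tolerates dilute acid.

Step 22
Reactants: 34 ketone
Product: 35 C8 exocyclic methylene compound (dibromodimethoxy arene)
Conditions: Ph3PCH3Br, KOt-Bu, THF/toluene, 0 → 50 °C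
Reagents that add atoms: methyltriphenylphosphonium bromide, C[P+](c1ccccc1)(c1ccccc1)c1ccccc1.[Br-]
Why: Wittig methylenation of the ring ketone; the basic ylide cannot erode C9 because the trans-fused bicyclo[7.2.0] ketone is the thermodynamically preferred epimer, so no separate equilibration step is needed.

Step 23
Reactants: 35 dibromide
Product: 37 a3,a5-diformyl-a2,a4-dimethoxy compound, via dilithioarene 36 (not isolated)
Conditions: t-BuLi (4.4 equiv), THF/Et2O, −78 °C; DMF (10 equiv), −78 → 0 °C; aq. NH4Cl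
Reagents that add atoms: N,N-dimethylformamide, CN(C)C=O
Why: Twofold bromine–lithium exchange is faster than any deprotonation at −78 °C, each aryllithium is stabilised by two flanking oxygen substituents, and the DMF quench (Bouveault formylation) avoids the acidic formylation media that the exocyclic alkene would not survive.

Step 24
Reactants: 37 dialdehyde dimethyl ether
Product: 38 target CNP0253700.3, (1R,4R,5S,9S,1'S)
Conditions: MgI2·OEt2 (6 equiv), toluene/Et2O, 80 °C; cold aq. citric acid
Reagents that add atoms: none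
Why: Chelation of magnesium between each formyl oxygen and the ortho methoxy oxygen activates both methyl ethers for SN2 attack by iodide at methyl, a pathway closed to the tertiary C4–O bond, and the mild Lewis acid should leave the exocyclic alkene intact.

Compound list
1 | 5,7-dimethoxycoumarin | COc1cc(OC)c2ccc(=O)oc2c1 | starting material
2 | phenylboronic acid | OB(O)c1ccccc1 | starting material
3 | (4S)-5,7-dimethoxy-4-phenylchroman-2-one | O=C1C[C@@H](c2ccccc2)c2c(OC)cc(OC)cc2O1 | intermediate
4 | tert-butyl(3-iodopropoxy)dimethylsilane | CC(C)(C)[Si](C)(C)OCCCI | starting material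
5 | lithium enolate of 3 | [Li+].[O-]C1=C[C@@H](c2ccccc2)c2c(OC)cc(OC)cc2O1 | intermediate
6 | (3R,4S)-3-[3-(tert-butyldimethylsilyloxy)propyl]-5,7-dimethoxy-4-phenylchroman-2-one (trans) | CC(C)(C)[Si](C)(C)OCCC[C@@H]1[C@@H](c2ccccc2)c2c(OC)cc(OC)cc2OC1=O | intermediate
7 | lithium enolate of 6 (C5 planar) | [Li+].[O-]C1=C(CCCO[Si](C)(C)C(C)(C)C)[C@@H](c2ccccc2)c2c(OC)cc(OC)cc2O1 | intermediate
8 | (3S,4S)-3-[3-(tert-butyldimethylsilyloxy)propyl]-5,7-dimethoxy-4-phenylchroman-2-one (cis) | CC(C)(C)[Si](C)(C)OCCC[C@H]1[C@@H](c2ccccc2)c2c(OC)cc(OC)cc2OC1=O | intermediate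
9 | (3S,4S)-3-[3-(tert-butyldimethylsilyloxy)propyl]-5,7-dimethoxy-2-methylidene-4-phenylchroman | CC(C)(C)[Si](C)(C)OCCC[C@H]1[C@@H](c2ccccc2)c2c(OC)cc(OC)cc2OC1=C | intermediate
10 | methyl acrylate | C=CC(=O)OC | starting material
11 | methyl 3-{(2R,3S,4S)-3-[3-(tert-butyldimethylsilyloxy)propyl]-5,7-dimethoxy-2-methyl-4-phenylchroman-2-yl}propanoate | CC(C)(C)[Si](C)(C)OCCC[C@H]1[C@@H](c2ccccc2)c2c(OC)cc(OC)cc2O[C@]1(C)CCC(=O)OC | intermediate
12 | 3-{(2R,3S,4S)-3-[3-(tert-butyldimethylsilyloxy)propyl]-5,7-dimethoxy-2-methyl-4-phenylchroman-2-yl}propanal | CC(C)(C)[Si](C)(C)OCCC[C@H]1[C@@H](c2ccccc2)c2c(OC)cc(OC)cc2O[C@]1(C)CCC=O | intermediate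
13 | (2R,3S,4S)-2-(but-3-en-1-yl)-3-[3-(tert-butyldimethylsilyloxy)propyl]-5,7-dimethoxy-2-methyl-4-phenylchroman | CC(C)(C)[Si](C)(C)OCCC[C@H]1[C@@H](c2ccccc2)c2c(OC)cc(OC)cc2O[C@]1(C)CCC=C | intermediate
14 | 3-[(2R,3S,4S)-2-(but-3-en-1-yl)-5,7-dimethoxy-2-methyl-4-phenylchroman-3-yl]propan-1-ol | OCCC[C@H]1[C@@H](c2ccccc2)c2c(OC)cc(OC)cc2O[C@]1(C)CCC=C | intermediate
15 | 3-[(2R,3S,4S)-2-(but-3-en-1-yl)-5,7-dimethoxy-2-methyl-4-phenylchroman-3-yl]propanal | O=CCC[C@H]1[C@@H](c2ccccc2)c2c(OC)cc(OC)cc2O[C@]1(C)CCC=C | intermediate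
16 | 5-[(2R,3S,4S)-2-(but-3-en-1-yl)-5,7-dimethoxy-2-methyl-4-phenylchroman-3-yl]pent-1-en-3-ol (C8 epimers) | C=CC(O)CC[C@H]1[C@@H](c2ccccc2)c2c(OC)cc(OC)cc2O[C@]1(C)CCC=C | intermediate
17 | 5-[(2R,3S,4S)-2-(but-3-en-1-yl)-5,7-dimethoxy-2-methyl-4-phenylchroman-3-yl]pent-1-en-3-one | C=CC(=O)CC[C@H]1[C@@H](c2ccccc2)c2c(OC)cc(OC)cc2O[C@]1(C)CCC=C | intermediate
18 | (4R,5S,1'S)-chroman-fused (Z)-cyclononenone, C8 ketone, C1=C9 | O=C1CC[C@H]2[C@@H](c3ccccc3)c3c(OC)cc(OC)cc3O[C@]2(C)CC/C=C\1 | intermediate
19 | 2-nitropropane | CC(C)[N+](=O)[O-] | starting material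
20 | trimethylsilyl propan-2-ylideneazinate | CC(C)=[N+]([O-])O[Si](C)(C)C | intermediate
21 | (1R,4R,5S,1'S)-C8 trimethylsilyl enol ether with C1 2-nitropropan-2-yl group | C1C[C@H]2[C@@H](c3ccccc3)c3c(OC)cc(OC)cc3O[C@]2(C)CC[C@@H](C(C)(C)[N+](=O)[O-])/C=C1/O[Si](C)(C)C | intermediate
22 | formaldehyde | C=O | starting material
23 | (1R,4R,5S,9R,1'S)-C8 ketone, C9 hydroxymethyl, C1 2-nitropropan-2-yl (trans) | O=C1CC[C@H]2[C@@H](c3ccccc3)c3c(OC)cc(OC)cc3O[C@]2(C)CC[C@@H](C(C)(C)[N+](=O)[O-])[C@@H]1CO | intermediate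
24 | C8 ethylene ketal, C10 O-trimethylsilyl ether | C1COC2(O1)CC[C@H]3[C@@H](c4ccccc4)c4c(OC)cc(OC)cc4O[C@]3(C)CC[C@@H](C(C)(C)[N+](=O)[O-])[C@@H]2CO[Si](C)(C)C | intermediate
25 | C8 ethylene ketal, C10 alcohol, C11 nitro | C1COC2(O1)CC[C@H]3[C@@H](c4ccccc4)c4c(OC)cc(OC)cc4O[C@]3(C)CC[C@@H](C(C)(C)[N+](=O)[O-])[C@@H]2CO | intermediate
26 | C8 ethylene ketal, C10 mesylate, C11 nitro | C1COC2(O1)CC[C@H]3[C@@H](c4ccccc4)c4c(OC)cc(OC)cc4O[C@]3(C)CC[C@@H](C(C)(C)[N+](=O)[O-])[C@@H]2COS(C)(=O)=O | intermediate
27 | C8 ethylene ketal, C10 mesylate, C11 primary amine | C1COC2(O1)CC[C@H]3[C@@H](c4ccccc4)c4c(OC)cc(OC)cc4O[C@]3(C)CC[C@@H](C(C)(C)N)[C@@H]2COS(C)(=O)=O | intermediate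
28 | (1R,4R,5S,9R,1'S)-trans-fused 2,2-dimethylpyrrolidine, C8 ketal, dimethoxy arene | C1COC2(O1)CC[C@H]3[C@@H](c4ccccc4)c4c(OC)cc(OC)cc4O[C@]3(C)CC[C@@H]3[C@@H]2CNC3(C)C | intermediate
29 | trifluoroacetate salt of 28 | C1COC2(O1)CC[C@H]3[C@@H](c4ccccc4)c4c(OC)cc(OC)cc4O[C@]3(C)CC[C@@H]3[C@@H]2C[NH2+]C3(C)C.[O-]C(=O)C(F)(F)F | intermediate
30 | (1R,4R,5S,9R,1'S)-trans-fused 2,2-dimethylpyrrolidine, C8 ketal, a3,a5-dibromo-a2,a4-dimethoxy arene | C1COC2(O1)CC[C@H]3[C@@H](c4ccccc4)c4c(OC)c(Br)c(OC)c(Br)c4O[C@]3(C)CC[C@@H]3[C@@H]2CNC3(C)C | intermediate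
31 | 1,1-diazene (N-nitrene) of 30 | C1COC2(O1)CC[C@H]3[C@@H](c4ccccc4)c4c(OC)c(Br)c(OC)c(Br)c4O[C@]3(C)CC[C@@H]3[C@@H]2C[N+](=[N-])C3(C)C | intermediate
32 | singlet 1,4-biradical (C10 primary, C11 tertiary) | C1COC2(O1)CC[C@H]3[C@@H](c4ccccc4)c4c(OC)c(Br)c(OC)c(Br)c4O[C@]3(C)CC[C@@H]([C](C)C)[C@@H]2[CH2] | intermediate
33 | (1R,4R,5S,9S,1'S)-trans-fused gem-dimethylcyclobutane, C8 ketal, dibromodimethoxy arene | C1COC2(O1)CC[C@H]3[C@@H](c4ccccc4)c4c(OC)c(Br)c(OC)c(Br)c4O[C@]3(C)CC[C@@H]3[C@@H]2CC3(C)C | intermediate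
34 | C8 ketone with trans-fused cyclobutane, dibromodimethoxy arene | O=C1CC[C@H]2[C@@H](c3ccccc3)c3c(OC)c(Br)c(OC)c(Br)c3O[C@]2(C)CC[C@@H]2[C@@H]1CC2(C)C | intermediate
35 | C8 exocyclic methylene, dibromodimethoxy arene | C=C1CC[C@H]2[C@@H](c3ccccc3)c3c(OC)c(Br)c(OC)c(Br)c3O[C@]2(C)CC[C@@H]2[C@@H]1CC2(C)C | intermediate
36 | a3,a5-dilithio arene | C=C1CC[C@H]2[C@@H](c3ccccc3)c3c(OC)c([Li])c(OC)c([Li])c3O[C@]2(C)CC[C@@H]2[C@@H]1CC2(C)C | intermediate
37 | a3,a5-diformyl-a2,a4-dimethoxy compound | C=C1CC[C@H]2[C@@H](c3ccccc3)c3c(OC)c(C=O)c(OC)c(C=O)c3O[C@]2(C)CC[C@@H]2[C@@H]1CC2(C)C | intermediate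
38 | CNP0253700.3, (1R,4R,5S,9S,1'S) | C=C1CC[C@H]2[C@@H](c3ccccc3)c3c(O)c(C=O)c(O)c(C=O)c3O[C@]2(C)CC[C@@H]2[C@@H]1CC2(C)C | target

Total step count: 24
Longest linear sequence: 23 (steps 1–12 and 14–24; step 13 is a one-step side branch)

Steps most likely to fail

1. Step 20 (ring contraction).
- What may go wrong: once N2 has left, the purely dialkyl 1,4-biradical may cleave its central C1–C9 bond and so open the nine-membered ring, or disproportionate by hydrogen transfer from a C11 methyl group. Before that, the 1,1-diazene may tautomerise at C10–H or dimerise, because the C10 terminus has no radical-stabilising group.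
- Fallback (sets out from 18, returns at 34): the cyclobutane is closed by a polar C9–C10 bond formation that needs no nitrogen. Lewis-acid-catalysed Mukaiyama–Michael addition of the tert-butyldimethylsilyl ketene acetal of methyl isobutyrate to enone 18 should give the silyl enol ether ester F1. LiAlH4 then reduces the ester to the neopentyl alcohol F2, and TsCl/pyridine gives the tosylate F3. Anhydrous Bu4NF releases the regiodefined C9 enolate, which alkylates C10 in a 4-exo-tet closure to the debromo cyclobutyl ketone F4, the basic medium leaving C9 in the more stable trans fusion. NBS (2 equiv) then gives 34.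

2. Step 12 (ring-closing metathesis).
- What may go wrong: intermolecular metathesis to dimers and oligomers may win over closure of the strained nine-membered ring. The two arms must reach each other from a chroman that suffers either a methyl/phenyl syn-axial contact or a peri clash in the reactive conformers. The catalyst may also be slowed by chelation to the vinyl ketone, and the butenyl alkene may migrate.
- Fallback (sets out from 12, returns at 18): an irreversible Nozaki–Hiyama–Kishi closure of the C8–C9 bond. Stork–Zhao olefination of aldehyde 12 (Ph3PCH2I iodide, NaN(SiMe3)2, THF/DMPU, −78 °C) should give the Z-vinyl iodide F5. Bu4NF gives the alcohol F6, and Dess–Martin periodinane gives the iodo aldehyde F7. CrCl2 (excess) with NiCl2 (catalytic) in DMSO/THF under high dilution closes the ring to the cyclic Z-allylic alcohol F8, and Dess–Martin oxidation gives 18.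

3. Step 14 (silyl nitronate Michael addition).
- What may go wrong: addition of the hindered tertiary nitronate to the twisted medium-ring enone may be slow or reversible. Facial selectivity at C1 may be poor if ring bias and catalyst oppose each other. Premature loss of the silyl group would erase the C8=C9 regiochemical information.
- Fallback (sets out from 18, returns at 28): an irreversible organocopper addition, with nitrogen brought in later. Isopropenyl cuprate (CH2=C(CH3)MgBr, CuBr·SMe2, Me3SiCl, THF, −78 °C) should add to the peripheral face of 18 and give the isopropenyl silyl enol ether F9. Aqueous HCHO/Sc(OTf)3 gives the hydroxymethyl ketone F10, and (Me3SiOCH2)2/Me3SiOTf gives the ketal F11. Cobalt-catalysed Markovnikov hydroazidation (Co(BF4)2·6H2O, Schiff-base ligand, TsN3, PhSiH3, EtOH) places nitrogen on C11 to give the tertiary azide F12. MsCl/Et3N gives the azido mesylate F13, and Staudinger reduction (PMe3, THF/H2O) followed by spontaneous 5-exo-tet closure gives 28.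

Further compounds
F1 | step 20 | C8 tert-butyldimethylsilyl enol ether with C1–CMe2CO2Me | C1C[C@H]2[C@@H](c3ccccc3)c3c(OC)cc(OC)cc3O[C@]2(C)CC[C@@H](C(C)(C)C(=O)OC)/C=C1/O[Si](C)(C)C(C)(C)C
F2 | step 20 | C8 silyl enol ether with C1–CMe2CH2OH | C1C[C@H]2[C@@H](c3ccccc3)c3c(OC)cc(OC)cc3O[C@]2(C)CC[C@@H](C(C)(C)CO)/C=C1/O[Si](C)(C)C(C)(C)C
F3 | step 20 | C8 silyl enol ether with C1–CMe2CH2OTs | C1C[C@H]2[C@@H](c3ccccc3)c3c(OC)cc(OC)cc3O[C@]2(C)CC[C@@H](C(C)(C)COS(=O)(=O)c3ccc(C)cc3)/C=C1/O[Si](C)(C)C(C)(C)C
F4 | step 20 | debromo C8 ketone with trans-fused gem-dimethylcyclobutane | O=C1CC[C@H]2[C@@H](c3ccccc3)c3c(OC)cc(OC)cc3O[C@]2(C)CC[C@@H]2[C@@H]1CC2(C)C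
F5 | step 12 | (Z)-4-iodobut-3-enyl chroman silyl ether | CC(C)(C)[Si](C)(C)OCCC[C@H]1[C@@H](c2ccccc2)c2c(OC)cc(OC)cc2O[C@]1(C)CC/C=C\I
F6 | step 12 | (Z)-vinyl iodide primary alcohol | OCCC[C@H]1[C@@H](c2ccccc2)c2c(OC)cc(OC)cc2O[C@]1(C)CC/C=C\I
F7 | step 12 | (Z)-vinyl iodide C8 aldehyde | O=CCC[C@H]1[C@@H](c2ccccc2)c2c(OC)cc(OC)cc2O[C@]1(C)CC/C=C\I
F8 | step 12 | chroman-fused (Z)-cyclononenol (C8 epimers) | OC1CC[C@H]2[C@@H](c3ccccc3)c3c(OC)cc(OC)cc3O[C@]2(C)CC/C=C\1
F9 | step 14 | C8 trimethylsilyl enol ether with C1 isopropenyl | C1C[C@H]2[C@@H](c3ccccc3)c3c(OC)cc(OC)cc3O[C@]2(C)CC[C@@H](C(C)=C)/C=C1/O[Si](C)(C)C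
F10 | step 14 | C8 ketone, C9 hydroxymethyl, C1 isopropenyl (trans) | O=C1CC[C@H]2[C@@H](c3ccccc3)c3c(OC)cc(OC)cc3O[C@]2(C)CC[C@@H](C(C)=C)[C@@H]1CO
F11 | step 14 | C8 ethylene ketal of F10 | C1COC2(O1)CC[C@H]3[C@@H](c4ccccc4)c4c(OC)cc(OC)cc4O[C@]3(C)CC[C@@H](C(C)=C)[C@@H]2CO
F12 | step 14 | C8 ketal, C11 tertiary azide, C10 alcohol | C1COC2(O1)CC[C@H]3[C@@H](c4ccccc4)c4c(OC)cc(OC)cc4O[C@]3(C)CC[C@@H](C(C)(C)N=[N+]=[N-])[C@@H]2CO
F13 | step 14 | C8 ketal, C11 tertiary azide, C10 mesylate | C1COC2(O1)CC[C@H]3[C@@H](c4ccccc4)c4c(OC)cc(OC)cc4O[C@]3(C)CC[C@@H](C(C)(C)N=[N+]=[N-])[C@@H]2COS(C)(=O)=O
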